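I left you three flasks, and the leftover to watch in each was the fraction of its charge of second nucleophile not yet decomposed.

| setting | spring | dawn | summer |
|---|---|---|---|
| starting material | 0.14 M (fed, over 10 h) | 0.14 M | 0.14 M |
| first nucleophile | 0.133 M | 0.133 M | 0.133 M (fed, over 10 h) |
| second nucleophile | 0.560 M | 0.560 M | 0.560 M |
| capture agent | 0.140 M | 0.140 M | 0.140 M |
| time | 25 h | 25 h | 25 h |
| remark | all else is in the flask from the start; the feed brings no volume worth counting | everything together at the start | all else is in the flask from the start; the feed brings no volume worth counting |

    first nucleophile + open intermediate → target (k1 = 98.4 M⁻¹ h⁻¹)
    open intermediate + capture agent → trapped intermediate (k2 = 0.146 M⁻¹ h⁻¹)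
    starting material → open intermediate (k3 = 0.0153 h⁻¹)
    starting material + target → side product (k4 = 0.117 M⁻¹ h⁻¹)
    second nucleophile + open intermediate → other capture product (k5 = 55.7 M⁻¹ h⁻¹)
    second nucleophile → decomposed reagent (k6 = 0.0850 h⁻¹)

- a species is counted by the starting material in it: one side product counts as two
- run time (spring): 25 h

- which flask leads in share of target in target plus other capture product ("all alike" within 1.5 percentage points) (spring / dawn / summer / all alike)
- share of target in target plus other capture product at the end, spring
- share of target in target plus other capture product at the end, dawn
- share of target in target plus other capture product at the end, summer

**In the flasks.** Starting material opened slowly, with a half-life of 45 h in dawn. The open intermediate was captured far faster, its half-life by the first nucleophile in dawn being 0.053 h. I set the capture agent aside because its half-life against the open intermediate in dawn, 34 h, was far longer. Each opening was therefore split between the two nucleophiles.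

**The split.** At the start the pseudo-first-order capture by the second nucleophile outran that by the first by a capture ratio of 2.38. That ratio fell with the fraction of second nucleophile left, whose half-life in dawn was 8.2 h, so by my reckoning the two drew level at 10.2 h. I took the opening rate as steady and integrated the target's share of each opening in closed form. From the mean moment of a feed to the end this gave the target-hours 11.9 h. From the start, for dawn, it gave 13.6 h.

**My reckoning.** I treated a feed as arriving whole at its mean moment. Spring therefore opened for 20.0 h, while summer opened for 25 h and, in this reckoning, gave its openings before that moment to the second nucleophile. Against side product I kept 0.849 of the target in spring and summer, and 0.815 in dawn. The shares came to 55.5 % for spring, 49.3 % for dawn and 43.5 % for summer, so the lead went to spring.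

**Hands off.** I asked you not to hurry the spring feed, because at the start the second nucleophile's capture was the faster.

**The outcome.** The forecast named spring, with 53.5 %, 47 % and 43 % for spring, dawn and summer, since “anything that opens late goes mostly to target”. The simulation put spring ahead, with 54.4 %, 48.6 % and 42.9 % in that order, and spring lay 1.1 percentage points under my figure. The neighbouring flask was spring with 0.33 M of first nucleophile. There the capture ratio at the start was 0.961, and target-hours rose from 11.9 h to 15.5 h, which reckoned a share of 74.8 %. That flask gave 73.9 %, with target at 17.5 % of the charge.

Its constants are invented; no experiment stands behind them.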